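## The problem

Target 27 is 5-hydroxy-7-(3-methylbut-2-enyloxy)-3-(2,4-dihydroxyphenyl)chromen-4-one. It is an isoflavone: a benzo ring (ring A) is fused across C4a–C8a of a 4-pyranone (ring C), and a resorcinol ring (ring B) sits on C3. There is no stereocentre, so every difficulty is one of position and of functional-group tolerance. Four phenolic oxygens must end in three different states: O7 as a prenyl ether, O5 free and chelated to the C4 carbonyl, O2' and O4' free. The prenyl ether can ionise in acid and its alkene rules out hydrogenolysis, and the pyranone ring opens with hydroxide and adds hard nucleophiles. Ring A is a resorcinol unit whose C5 oxygen lies peri to C4=O, and whose C4a–C8a bond is at the same time the enone C=C bond of a 4-pyranone. A pyranone with a ketene precursor on the carbon that becomes C8a and a free C–H on the carbon that becomes C4a can therefore receive C5–C8 in one benzannulation with an oxygenated alkyne. That construction delivers O5 as a free phenol and O7 as a separately addressable ether.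

## Retrosynthesis

**27 ⇒ 26.** The last bonds cut are the two O–CH2 acetal bonds on ring B. Methoxymethyl ethers are chosen because they must pass an aryllithium, a palladium coupling, an oxidation, visible light and fluoride. Benzyl ethers would need hydrogenolysis, which the prenyl alkene does not survive, and methyl ethers would need a boron halide, which the prenyl ether does not survive. The forward step must cleave an aryl acetal faster than the allylic ether ionises.

**26 ⇒ 23 + 24.** The O7–CH2 bond is cut next. The prenyl group cannot ride through ring construction on the alkyne, because an allyl ynol ether would rearrange sigmatropically. O7 is therefore carried as a silyl ether in 23 and exchanged for the group from prenyl bromide 24. In 23 the ring construction has already told the two ring A oxygens apart: O7 is silylated and O5 is a free, chelated phenol. Fluoride therefore releases a single phenoxide, and no selective alkylation of a 5,7-diol has to be arranged.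

**23 ⇒ 13 + 18 (key disconnection).** Four bonds of ring A are cut: C8–C8a, C5–C6, C7–C8 and C4a–C5. What remains is the monocyclic pyranonyl diazo ketone 13 and (triisopropylsilyloxy)acetylene 18. The usual isoflavone cuts through ring C (deoxybenzoin closure, or a 3-halochromone coupling) keep a phloroglucinol ring A whose oxygens must be told apart afterwards. This cut builds ring A with the difference already in place. Pyranone C2 of 13 becomes C8a, pyranone C3 becomes C4a, and the aryl-bearing pyranone C5 becomes chromone C3. The forward reaction must give a regioselective ketene–alkyne addition and must close onto pyranone C3, passing through ketene 19, cyclobutenone 20, dienylketene 21 and dienone 22.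

**13 ⇒ 9 + 10, and 9 ⇒ 7.** The bond between the acyl carbon and the diazo carbon is cut, leading to carboxylic acid 9 and (trimethylsilyl)diazomethane 10. Acylation of a diazoalkane is preferred to diazo transfer because the acid is one oxidation step from the hydroxymethyl group that kojic acid already carries, so 9 is traced to alcohol 7. The forward reactions must not touch the electron-rich ring B or the acetals.

**7 ⇒ 6 + 4.** The bond between pyranone C5 and ring B (later chromone C3–C1') is cut as a Suzuki–Miyaura coupling of enol triflate 6 with pinacol boronate 4. This puts the aryl group on the pyranone before ring A exists, so the coupling partner is a small, unhindered triflate. Triflate 6 comes in one step from kojic acid 5, whose only acidic hydroxyl is the one to be replaced. Boronate 4 comes from 4-bromoresorcinol 1 through the protected bromide 2.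

**18 ⇒ 14 + 15.** The O–Si bond and the C–O bond of the siloxyalkyne are cut, leading to acetylene 14, an oxygen-transfer reagent and silyl triflate 15. A bulky silyl group is needed so that the ynolate is silylated on oxygen and the ynol ether survives isolation.

## Roads not taken

**Alternative 1:** The pyranone ring is cut at O1–C2 and C3–C4. In the forward direction, photolysis of benzodioxinone A2 would release quinoketene A3. Its acylketene unit would add enol ether A4 as a heterodiene, and loss of the methoxy group from the adduct would give isoflavone A1.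
- Merits: the step is convergent and fixes the aryl group on C3 through the polarity of the enol ether. Simple acylketenes are known to add enol ethers in this way, so it is arguably closer to precedent than the chosen key step. Ring A is bought, which saves the steps that build 13.
- Weak points: A4 is a styrene that absorbs light and can isomerise or dimerise. Quinoketenes are usually intercepted by heteroatom nucleophiles, not by alkenes. A1 carries two identical benzyl ethers, which must come off by hydrogenolysis before the prenyl group can be introduced, so the end game is one step longer.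
- Comparison: overall length is similar. The chosen plan sets against it an O7 that is already distinguished, a route with no benzyl stage, and the aryl–pyranone bond made by a routine coupling.

**Alternative 2:** The cut is at C4a–C4, C3–C4 and O1–C2. A three-component carbonylative Suzuki coupling of iodophenol A6 with vinylboronate A7 (Pd(OAc)2 with a phosphine) would give an α-aryl enone. Its phenoxide would close onto the methylene carbon to give racemic isoflavanone A5.
- Merits: every reaction type is known, so the key step carries less risk than the one chosen here.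
- Weak points: A5 is at the wrong oxidation level and has a stereocentre that is made only to be destroyed, so a separate dehydrogenation to A1 is needed. The iodide of A6 is flanked by two oxygen substituents, which slows oxidative addition and acyl transfer. A7 is an α-aryl vinylboronate that is prone to protodeboronation. The benzyl problem of alternative 1 returns.
- Comparison: this is the safer route, but it is longer by the dehydrogenation and the debenzylation. The chosen plan offers direct delivery of the chromone oxidation level and of the O5/O7 difference.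

**Alternative 3:** Only C4–C4a is cut. The aryloxyacrylic acid A9 would close in P2O5/MeSO3H through an acylium ion to tetramethyl ether A8.
- Merits: this is the most robust and scalable way to the isoflavone skeleton. The symmetric ring A needs no regiocontrol and the reagents are cheap.
- Weak points: acetals and silyl ethers do not survive the medium, so all four oxygens must be methyl ethers. Exhaustive demethylation would give tetraol A10, and O7 would then have to be prenylated selectively beside three other free phenols. The electron-rich ring B of A9 can also be acylated or sulfonated.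
- Comparison: the core is reached faster and more reliably than by the chosen plan, but the protecting-group end game is the weakest of the four. The chosen plan accepts a less proven ring construction in exchange for orthogonal oxygens.

Key step: step 8

Assumption: siloxyalkyne 18 is treated as a compound to be made (step 7), not bought; acetylene, prenyl bromide and the reagents on the reagent lines are taken as catalogue chemicals.

## Route

Step 1
Reactants: 1 4-bromoresorcinol
Product: 2 1-bromo-2,4-bis(methoxymethoxy)benzene
Conditions: MeOCH2Cl (2.5 equiv), i-Pr2NEt, CH2Cl2, 0 to 25 °C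
Reagents that add atoms: chloromethyl methyl ether, COCCl
Why: Double O-alkylation of the phenols (Williamson-type ether synthesis with an α-chloro ether); the hindered amine only takes up HCl and the aryl bromide is untouched.

Step 2
Reactants: 2 1-bromo-2,4-bis(methoxymethoxy)benzene
Product: 4 2-[2,4-bis(methoxymethoxy)phenyl]-4,4,5,5-tetramethyl-1,3,2-dioxaborolane, via aryllithium 3 (not isolated)
Conditions: n-BuLi, THF, −78 °C; i-PrOBpin, −78 to 25 °C; aq NH4Cl
Reagents that add atoms: 2-isopropoxy-4,4,5,5-tetramethyl-1,3,2-dioxaborolane, CC(C)OB1OC(C)(C)C(C)(C)O1; n-butyllithium, [Li]CCCC (lithium only in intermediate 3)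
Why: Bromine–lithium exchange at −78 °C is faster than any attack on the acetals and the ortho acetal oxygen holds the lithium; aryllithium 3 adds to the borate and the ate complex loses isopropoxide on work-up (borylation of an organolithium), giving a pinacol boronate that stores better than the free boronic acid.

Step 3
Reactants: 5 kojic acid
Product: 6 6-(hydroxymethyl)-4-oxo-4H-pyran-3-yl trifluoromethanesulfonate
Conditions: PhNTf2 (1.05 equiv), Et3N, DMF, 0 to 25 °C
Reagents that add atoms: N-phenylbis(trifluoromethanesulfonimide), O=S(=O)(N(c1ccccc1)S(=O)(=O)C(F)(F)F)C(F)(F)F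
Why: Chemoselective O-sulfonylation: the amine deprotonates only the acidic enolic hydroxyl, and the mild triflyl donor reacts with that vinylogous carboxylate but not with a neutral primary alcohol; the product is an α-triflyloxy enone ready for cross-coupling.

Step 4
Reactants: 6 6-(hydroxymethyl)-4-oxo-4H-pyran-3-yl trifluoromethanesulfonate; 4 2-[2,4-bis(methoxymethoxy)phenyl]-4,4,5,5-tetramethyl-1,3,2-dioxaborolane
Product: 7 5-[2,4-bis(methoxymethoxy)phenyl]-2-(hydroxymethyl)-4H-pyran-4-one
Conditions: Pd(PPh3)4 (5 mol %), K3PO4, 1,4-dioxane–H2O, 80 °C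
Reagents that add atoms: none
Why: Suzuki–Miyaura coupling: zerovalent palladium inserts readily into the C–O bond of the electron-poor α-triflyloxy enone, phosphate activates the boronate for transmetalation, and the free primary alcohol and the acetals are inert; a small excess of 4 covers protodeboronation of the electron-rich ortho-alkoxy boronate.

Step 5
Reactants: 7 5-[2,4-bis(methoxymethoxy)phenyl]-2-(hydroxymethyl)-4H-pyran-4-one
Product: 9 5-[2,4-bis(methoxymethoxy)phenyl]-4-oxo-4H-pyran-2-carboxylic acid, via aldehyde 8 (not isolated)
Conditions: TEMPO (0.2 equiv), PhI(OAc)2 (2.2 equiv), MeCN–H2O (1:1), 25 °C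
Reagents that add atoms: water, O
Why: TEMPO-catalysed oxidation with PhI(OAc)2 as terminal oxidant: the oxoammonium ion takes the activated primary alcohol to aldehyde 8, whose hydrate (favoured on the electron-poor pyranone) is oxidised again to the acid; the system holds no active halogen, so ring B is not halogenated, and the acetic acid released is too weak to cleave the acetals.

Step 6
Reactants: 9 5-[2,4-bis(methoxymethoxy)phenyl]-4-oxo-4H-pyran-2-carboxylic acid; 10 (trimethylsilyl)diazomethane
Product: 13 2-diazo-1-{5-[2,4-bis(methoxymethoxy)phenyl]-4-oxo-4H-pyran-2-yl}ethanone, via mixed anhydride 11 (not isolated), via C-silyl diazoketone 12 (not isolated)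
Conditions: i-BuOCOCl, N-methylmorpholine, THF, −15 °C; Me3SiCHN2 (2 equiv), MeCN, 0 to 25 °C; aq NaHCO3
Reagents that add atoms: isobutyl chloroformate, CC(C)COC(Cl)=O (atoms only in intermediate 11)
Why: Acylation of a diazoalkane by a mixed carbonic anhydride (first stage of an Arndt–Eistert sequence): the nucleophilic diazo carbon attacks the more electrophilic pyranoyl carbonyl of 11 and the C-silyl diazo ketone 12 loses silicon on the bicarbonate work-up; no hydrogen chloride is formed, so the acetals are safe.

Step 7
Reactants: 14 acetylene; 15 triisopropylsilyl trifluoromethanesulfonate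
Product: 18 (triisopropylsilyloxy)acetylene, via lithium acetylide 16 (not isolated), via lithium ethynolate 17 (not isolated)
Conditions: C2H2 (excess), n-BuLi, THF, −78 °C; t-BuOOLi (from t-BuOOH, LiN(SiMe3)2), −78 to −10 °C; i-Pr3SiOTf, −78 to 0 °C; pentane, distillation
Reagents that add atoms: tert-butyl hydroperoxide, CC(C)(C)OO; n-butyllithium, [Li]CCCC (lithium only in intermediates 16 and 17)
Why: Oxygen transfer from lithium tert-butyl peroxide to a lithium acetylide (electrophilic hydroxylation of a carbanion) gives ynolate 17, and the hard, bulky silyl triflate silylates it on oxygen; excess acetylene keeps the acetylide at the monolithium stage.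

Step 8
Reactants: 13 2-diazo-1-{5-[2,4-bis(methoxymethoxy)phenyl]-4-oxo-4H-pyran-2-yl}ethanone; 18 (triisopropylsilyloxy)acetylene
Product: 23 5-hydroxy-7-(triisopropylsilyloxy)-3-[2,4-bis(methoxymethoxy)phenyl]chromen-4-one, via pyranonylketene 19 (not isolated), via cyclobutenone 20 (not isolated), via dienylketene 21 (not isolated), via dienone 22 (not isolated)
Conditions: 18 (3 equiv), hν (450 nm LED), ClCH2CH2Cl, 25 °C; then 80 °C
Reagents that add atoms: none
Why: Proposed new method: visible light excites the diazo ketone of 13, nitrogen is lost and the pyranonyl group migrates to the former diazo carbon (Wolff rearrangement, forming C8–C8a of the later chromone) to give ketene 19. The electron-rich CH terminus of siloxyalkyne 18 attacks the ketene carbonyl carbon (C5–C6) and the oxygen-bearing alkyne carbon bonds to the ketene CH (C7–C8), a [2+2] cycloaddition whose regiochemistry is fixed by the polarity of the ynol ether; it places the silyloxy group meta to the future hydroxyl and gives cyclobutenone 20. At 80 °C 20 opens by a reversible four-electron conrotatory cleavage of its C1–C4 bond to dienylketene 21; only the isomer with the pyranone cis to the ketene can react on, and the other returns to 20. Ring A then closes by a thermal disrotatory six-electron electrocyclisation between the ketene carbon and pyranone C3 (C4a–C5), the only possible site because the other neighbour of pyranone C2 is the ring oxygen, and dienone 22 enolises through its doubly activated C4a–H to the chelated phenol 23. The closest known reaction type is the Danheiser benzannulation of vinyl, aryl and heteroaryl diazomethyl ketones with siloxyalkynes, which has not been run with a 4-pyranone as the unsaturated partner; the C2=C3 bond of a 4-pyranone is only weakly aromatic and should behave like the alkene of a vinylketene. No stereocentre remains, since the single stereocentres of 20 and 22 are racemic and are erased on the way to 23. Light of 450 nm is chosen because only the diazo ketone should absorb there, so the aryl pyranone and the product chromone are not excited, and no silver salt is used because it would activate the siloxyalkyne.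

Step 9
Reactants: 23 5-hydroxy-7-(triisopropylsilyloxy)-3-[2,4-bis(methoxymethoxy)phenyl]chromen-4-one; 24 prenyl bromide (1-bromo-3-methylbut-2-ene)
Product: 26 5-hydroxy-3-[2,4-bis(methoxymethoxy)phenyl]-7-(3-methylbut-2-enyloxy)chromen-4-one, via ammonium phenoxide 25 (not isolated)
Conditions: Bu4NF (1.05 equiv), THF, 0 °C; then 24 (1.2 equiv), 0 to 25 °C
Reagents that add atoms: tetrabutylammonium fluoride, CCCC[N+](CCCC)(CCCC)CCCC.[F-] (cation only in intermediate 25)
Why: Fluoride cleaves the aryl silyl ether, which is activated because its phenoxide is a vinylogous carboxylate of the C4 carbonyl, and the 7-phenoxide 25 is alkylated in the same flask at the primary allylic bromide (Williamson ether synthesis, SN2); the 5-hydroxyl is less acidic and stays locked in its hydrogen bond to C4=O, so only O7 reacts.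

Step 10
Reactants: 26 5-hydroxy-3-[2,4-bis(methoxymethoxy)phenyl]-7-(3-methylbut-2-enyloxy)chromen-4-one
Product: 27 5-hydroxy-7-(3-methylbut-2-enyloxy)-3-(2,4-dihydroxyphenyl)chromen-4-one
Conditions: HCl (1 M), MeOH–THF (4:1), 25 °C; aq NaHCO3
Reagents that add atoms: none
Why: Acid-catalysed acetal cleavage (transacetalisation to methanol): the aryl methoxymethyl acetals ionise through an oxocarbenium ion far more easily than the aryl prenyl ether can lose an allyl cation in dilute acid at 25 °C, and the chelated 5-hydroxychromone is stable to these conditions.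

## Compound list

1 | 4-bromoresorcinol (4-bromobenzene-1,3-diol) | Oc1ccc(Br)c(O)c1 | starting material
2 | 1-bromo-2,4-bis(methoxymethoxy)benzene | COCOc1ccc(Br)c(OCOC)c1 | intermediate
3 | [2,4-bis(methoxymethoxy)phenyl]lithium | [Li]c1ccc(OCOC)cc1OCOC | intermediate (not isolated)
4 | 2-[2,4-bis(methoxymethoxy)phenyl]-4,4,5,5-tetramethyl-1,3,2-dioxaborolane | COCOc1ccc(B2OC(C)(C)C(C)(C)O2)c(OCOC)c1 | intermediate
5 | kojic acid (5-hydroxy-2-(hydroxymethyl)-4H-pyran-4-one) | O=c1cc(CO)occ1O | starting material
6 | 6-(hydroxymethyl)-4-oxo-4H-pyran-3-yl trifluoromethanesulfonate | O=c1cc(CO)occ1OS(=O)(=O)C(F)(F)F | intermediate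
7 | 5-[2,4-bis(methoxymethoxy)phenyl]-2-(hydroxymethyl)-4H-pyran-4-one | COCOc1ccc(-c2coc(CO)cc2=O)c(OCOC)c1 | intermediate
8 | 5-[2,4-bis(methoxymethoxy)phenyl]-4-oxo-4H-pyran-2-carbaldehyde | COCOc1ccc(-c2coc(C=O)cc2=O)c(OCOC)c1 | intermediate (not isolated)
9 | 5-[2,4-bis(methoxymethoxy)phenyl]-4-oxo-4H-pyran-2-carboxylic acid | COCOc1ccc(-c2coc(C(=O)O)cc2=O)c(OCOC)c1 | intermediate
10 | (trimethylsilyl)diazomethane | C[Si](C)(C)C=[N+]=[N-] | starting material
11 | 5-[2,4-bis(methoxymethoxy)phenyl]-4-oxo-4H-pyran-2-carboxylic 2-methylpropyl carbonic anhydride | CC(C)COC(=O)OC(=O)c1cc(=O)c(-c2ccc(OCOC)cc2OCOC)co1 | intermediate (not isolated)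
12 | 2-diazo-1-{5-[2,4-bis(methoxymethoxy)phenyl]-4-oxo-4H-pyran-2-yl}-2-(trimethylsilyl)ethanone | C[Si](C)(C)C(=[N+]=[N-])C(=O)c1cc(=O)c(-c2ccc(OCOC)cc2OCOC)co1 | intermediate (not isolated)
13 | 2-diazo-1-{5-[2,4-bis(methoxymethoxy)phenyl]-4-oxo-4H-pyran-2-yl}ethanone | [N-]=[N+]=CC(=O)c1cc(=O)c(-c2ccc(OCOC)cc2OCOC)co1 | intermediate
14 | acetylene | C#C | starting material
15 | triisopropylsilyl trifluoromethanesulfonate | CC(C)[Si](OS(=O)(=O)C(F)(F)F)(C(C)C)C(C)C | starting material
16 | lithium acetylide | [Li+].[C-]#C | intermediate (not isolated)
17 | lithium ethynolate | [Li+].[O-]C#C | intermediate (not isolated)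
18 | (triisopropylsilyloxy)acetylene | C#CO[Si](C(C)C)(C(C)C)C(C)C | intermediate
19 | 5-[2,4-bis(methoxymethoxy)phenyl]-2-(2-oxoethenyl)-4H-pyran-4-one | O=C=Cc1cc(=O)c(-c2ccc(OCOC)cc2OCOC)co1 | intermediate (not isolated)
20 | racemic 4-{5-[2,4-bis(methoxymethoxy)phenyl]-4-oxo-4H-pyran-2-yl}-3-(triisopropylsilyloxy)cyclobut-2-en-1-one | O=C1C=C(O[Si](C(C)C)(C(C)C)C(C)C)C1c1cc(=O)c(-c2ccc(OCOC)cc2OCOC)co1 | intermediate (not isolated)
21 | 5-[2,4-bis(methoxymethoxy)phenyl]-2-[(1E)-4-oxo-2-(triisopropylsilyloxy)buta-1,3-dien-1-yl]-4H-pyran-4-one (pyranone cis to the ketene carbon) | O=C=C/C(O[Si](C(C)C)(C(C)C)C(C)C)=C\c1cc(=O)c(-c2ccc(OCOC)cc2OCOC)co1 | intermediate (not isolated)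
22 | racemic 3-[2,4-bis(methoxymethoxy)phenyl]-7-(triisopropylsilyloxy)-4aH-chromene-4,5-dione | O=C1C=C(O[Si](C(C)C)(C(C)C)C(C)C)C=C2OC=C(c3ccc(OCOC)cc3OCOC)C(=O)C12 | intermediate (not isolated)
23 | 5-hydroxy-7-(triisopropylsilyloxy)-3-[2,4-bis(methoxymethoxy)phenyl]chromen-4-one | CC(C)[Si](Oc1cc(O)c2c(=O)c(-c3ccc(OCOC)cc3OCOC)coc2c1)(C(C)C)C(C)C | intermediate
24 | prenyl bromide (1-bromo-3-methylbut-2-ene) | CC(C)=CCBr | starting material
25 | tetrabutylammonium 5-hydroxy-3-[2,4-bis(methoxymethoxy)phenyl]-4-oxo-4H-chromen-7-olate | CCCC[N+](CCCC)(CCCC)CCCC.[O-]c1cc(O)c2c(=O)c(-c3ccc(OCOC)cc3OCOC)coc2c1 | intermediate (not isolated)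
26 | 5-hydroxy-3-[2,4-bis(methoxymethoxy)phenyl]-7-(3-methylbut-2-enyloxy)chromen-4-one | CC(C)=CCOc1cc(O)c2c(=O)c(-c3ccc(OCOC)cc3OCOC)coc2c1 | intermediate
27 | 5-hydroxy-7-(3-methylbut-2-enyloxy)-3-(2,4-dihydroxyphenyl)chromen-4-one | CC(C)=CCOc1cc(O)c2c(=O)c(-c3ccc(O)cc3O)coc2c1 | target

## Step count and risk

Total steps: 10. Longest linear sequence: 8 (steps 1, 2, 4, 5, 6, 8, 9, 10).

**Step 8 (key step, proposed new method).**
- What may go wrong:
  - Excitation of the aryl pyranone instead of the diazo group, leading to photoisomerisation of the 4-pyranone.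
  - Dipolar cycloaddition of the diazo ketone with the electron-rich alkyne before nitrogen is lost.
  - Dimerisation of ketene 19, or acylation of the product phenol by it.
  - Stalling at cyclobutenone 20, if ring opening gives mainly the dienylketene isomer that cannot cyclise.
- Fallback with known chemistry, setting out from boronate 4 and returning at 23: ring A is bought instead of built.
  - Commercial 2',4',6'-trihydroxyacetophenone is silylated at its unchelated 4-hydroxyl (i-Pr3SiCl, imidazole) to 1-[2,6-dihydroxy-4-(triisopropylsilyloxy)phenyl]ethanone F1.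
  - Condensation with N,N-dimethylformamide dimethyl acetal gives (E)-3-(dimethylamino)-1-[2,6-dihydroxy-4-(triisopropylsilyloxy)phenyl]prop-2-en-1-one F2.
  - I2 in the presence of pyridine cyclises and iodinates F2 to 5-hydroxy-3-iodo-7-(triisopropylsilyloxy)chromen-4-one F3.
  - Suzuki–Miyaura coupling of F3 with 4 (Pd(PPh3)4, K3PO4, dioxane with little water to spare the silyl ether) gives 23.

**Step 7.**
- What may go wrong:
  - Disproportionation of the monolithium acetylide on warming, before oxygen transfer.
  - Silylation of the unsubstituted ynolate on carbon instead of oxygen.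
  - Loss of the volatile product on concentration.
- Fallback, setting out from diazo ketone 13 and returning at 26: the siloxyalkyne is replaced by an alkoxyalkyne made by elimination, not oxidation.
  - Trichloroethylene and 2-(trimethylsilyl)ethanol with KH give (E)-1,2-dichloro-1-[2-(trimethylsilyl)ethoxy]ethene F4.
  - n-BuLi (2 equiv) and then methanol give [2-(ethynyloxy)ethyl]trimethylsilane F5.
  - The irradiation and heating sequence of step 8 with 13 and F5 gives 5-hydroxy-3-[2,4-bis(methoxymethoxy)phenyl]-7-[2-(trimethylsilyl)ethoxy]chromen-4-one F6.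
  - CsF in DMF at 60 °C expels the silylethyl group from F6, and prenyl bromide 24 traps the phenoxide to give 26.

**Step 6.**
- What may go wrong:
  - Dipolar addition of the diazoalkane, or of the product diazo ketone, across the acyl-activated C2=C3 bond of the pyranone.
  - Attack of the diazoalkane at the carbonate carbonyl of 11.
- Fallback, setting out from acid 9 and returning at 13: the diazo group is introduced by diazo transfer, with no free diazoalkane.
  - Acid 9 is converted through its mixed anhydride with MeNHOMe·HCl into N-methoxy-N-methyl-5-[2,4-bis(methoxymethoxy)phenyl]-4-oxo-4H-pyran-2-carboxamide F7.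
  - MeMgBr at −78 °C gives 2-acetyl-5-[2,4-bis(methoxymethoxy)phenyl]-4H-pyran-4-one F8.
  - LiN(SiMe3)2 and 2,2,2-trifluoroethyl trifluoroacetate give 4,4,4-trifluoro-1-{5-[2,4-bis(methoxymethoxy)phenyl]-4-oxo-4H-pyran-2-yl}butane-1,3-dione F9, used crude.
  - Methanesulfonyl azide, Et3N and water in MeCN (detrifluoroacetylative diazo transfer) give 13.

**Step 10.**
- What may go wrong: ionisation of the prenyl ether, or addition of methanol or HCl across its alkene, competing with acetal cleavage.
- Fallback, setting out from 23 and returning at 27: the acid step is moved ahead of the prenylation.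
  - HCl in methanol at 40 °C removes the two acetals while the aryl silyl ether, which is slow to solvolyse in acid, is kept. This gives 3-(2,4-dihydroxyphenyl)-5-hydroxy-7-(triisopropylsilyloxy)chromen-4-one F10.
  - One equivalent of Bu4NF then releases only the 7-phenoxide, the most acidic site, and prenyl bromide 24 alkylates it to give 27.
  - If the silyl ether is lost in the acid step, the same selectivity is sought with one equivalent of base.

## Further compounds

F1 | step 8 | 1-[2,6-dihydroxy-4-(triisopropylsilyloxy)phenyl]ethanone | CC(=O)c1c(O)cc(O[Si](C(C)C)(C(C)C)C(C)C)cc1O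
F2 | step 8 | (E)-3-(dimethylamino)-1-[2,6-dihydroxy-4-(triisopropylsilyloxy)phenyl]prop-2-en-1-one | CN(C)/C=C/C(=O)c1c(O)cc(O[Si](C(C)C)(C(C)C)C(C)C)cc1O
F3 | step 8 | 5-hydroxy-3-iodo-7-(triisopropylsilyloxy)chromen-4-one | CC(C)[Si](Oc1cc(O)c2c(=O)c(I)coc2c1)(C(C)C)C(C)C
F4 | step 7 | (E)-1,2-dichloro-1-[2-(trimethylsilyl)ethoxy]ethene | Cl/C=C(/Cl)OCC[Si](C)(C)C
F5 | step 7 | [2-(ethynyloxy)ethyl]trimethylsilane | C#COCC[Si](C)(C)C
F6 | step 7 | 5-hydroxy-3-[2,4-bis(methoxymethoxy)phenyl]-7-[2-(trimethylsilyl)ethoxy]chromen-4-one | C[Si](C)(C)CCOc1cc(O)c2c(=O)c(-c3ccc(OCOC)cc3OCOC)coc2c1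
F7 | step 6 | N-methoxy-N-methyl-5-[2,4-bis(methoxymethoxy)phenyl]-4-oxo-4H-pyran-2-carboxamide | CON(C)C(=O)c1cc(=O)c(-c2ccc(OCOC)cc2OCOC)co1
F8 | step 6 | 2-acetyl-5-[2,4-bis(methoxymethoxy)phenyl]-4H-pyran-4-one | CC(=O)c1cc(=O)c(-c2ccc(OCOC)cc2OCOC)co1
F9 | step 6 | 4,4,4-trifluoro-1-{5-[2,4-bis(methoxymethoxy)phenyl]-4-oxo-4H-pyran-2-yl}butane-1,3-dione | O=C(CC(=O)C(F)(F)F)c1cc(=O)c(-c2ccc(OCOC)cc2OCOC)co1
F10 | step 10 | 3-(2,4-dihydroxyphenyl)-5-hydroxy-7-(triisopropylsilyloxy)chromen-4-one | CC(C)[Si](Oc1cc(O)c2c(=O)c(-c3ccc(O)cc3O)coc2c1)(C(C)C)C(C)C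
A1 | alternative 1 | 5,7-bis(benzyloxy)-3-[2,4-bis(methoxymethoxy)phenyl]chromen-4-one | COCOc1ccc(-c2coc3cc(OCc4ccccc4)cc(OCc4ccccc4)c3c2=O)c(OCOC)c1
A2 | alternative 1 | 5,7-bis(benzyloxy)-2,2-dimethyl-4H-1,3-benzodioxin-4-one | CC1(C)OC(=O)c2c(O1)cc(OCc1ccccc1)cc2OCc1ccccc1
A3 | alternative 1 | 3,5-bis(benzyloxy)-6-(oxomethylidene)cyclohexa-2,4-dien-1-one | O=C=C1C(=O)C=C(OCc2ccccc2)C=C1OCc1ccccc1
A4 | alternative 1 | 1-[(E)-2-methoxyethenyl]-2,4-bis(methoxymethoxy)benzene | CO/C=C/c1ccc(OCOC)cc1OCOC
A5 | alternative 2 | racemic 5,7-bis(benzyloxy)-3-[2,4-bis(methoxymethoxy)phenyl]chroman-4-one | COCOc1ccc(C2COc3cc(OCc4ccccc4)cc(OCc4ccccc4)c3C2=O)c(OCOC)c1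
A6 | alternative 2 | 3,5-bis(benzyloxy)-2-iodophenol | Oc1cc(OCc2ccccc2)cc(OCc2ccccc2)c1I
A7 | alternative 2 | 2-{1-[2,4-bis(methoxymethoxy)phenyl]ethenyl}-4,4,5,5-tetramethyl-1,3,2-dioxaborolane | C=C(B1OC(C)(C)C(C)(C)O1)c1ccc(OCOC)cc1OCOC
A8 | alternative 3 | 5,7-dimethoxy-3-(2,4-dimethoxyphenyl)chromen-4-one | COc1ccc(-c2coc3cc(OC)cc(OC)c3c2=O)c(OC)c1
A9 | alternative 3 | (2Z)-3-(3,5-dimethoxyphenoxy)-2-(2,4-dimethoxyphenyl)prop-2-enoic acid | OC(=O)/C(=C\Oc1cc(OC)cc(OC)c1)c1ccc(OC)cc1OC
A10 | alternative 3 | 5,7-dihydroxy-3-(2,4-dihydroxyphenyl)chromen-4-one | O=c1c(-c2ccc(O)cc2O)coc2cc(O)cc(O)c12
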